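**Plan**

1. Retrosynthetic cuts: (i) the two C–CH2 bonds of the methylene bridge, (ii) the C2–C3 bond of the 2H-pyran ring, (iii) the C4–CH2(geranyl) bond at the quaternary carbon of the cyclohexadienone, (iv) the two aryl–acyl bonds.
2. Enabling feature: the pyran atoms O1–C2(CH3)2–C3H=C4H–C4a–C8a are a redox isomer of an aryl isopropyl ether (O1–C2–H) lying ortho to an ethynyl group (C4≡C3H). A 1,5-hydride shift from C2–H to C4 followed by C2–C3 closure turns a phenol protecting group into the gem-dimethylpyran, and placing the isopropyl group on the oxygen between the hexanoyl carbon C8 and the alkyne fixes the annulation regiochemistry.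
3. Forward, chromene half: phloroglucinol → hexanoyl ketone → bis-tosylate → ortho-iodide → isopropyl ether → ethynyl arene → pyran ring → detosylation → Mannich base.
4. Forward, dienone half: 2-methylphloroglucinol → C-acetyl derivative → dearomative geranylation, which creates the cyclohexadienone ring and its quaternary carbon; the two halves are joined last through the CH2 bridge.
5. Stereochemistry: the single stereocentre (4R) comes from a palladium-catalysed asymmetric allylic dearomatisation with a chiral bisphosphine ligand; the 2E olefin is carried in from geraniol; the tosyl helper groups leave in step 7.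

Key step: step 6

Assumption: the β-triketone ring is written throughout in the enol tautomer of the target SMILES, and step 11 uses whichever ligand enantiomer delivers the (R)-configured centre.

**Route**

Step 1
Reactants: 1 phloroglucinol; 2 hexanoyl chloride
Product: 3 1-(2,4,6-trihydroxyphenyl)hexan-1-one
Conditions: AlCl3 (3.5 equiv), CH2Cl2/PhNO2, 0 °C to 40 °C; HCl (aq) work-up
Reagents that add atoms: none
Why: Friedel–Crafts C-acylation of the strongly activated ring should stop at the mono-ketone because the chelated acyl group deactivates the ring toward a second acylation.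

Step 2
Reactants: 3 1-(2,4,6-trihydroxyphenyl)hexan-1-one
Product: 4 1-[2-hydroxy-4,6-bis(tosyloxy)phenyl]hexan-1-one
Conditions: TsCl (2.1 equiv), K2CO3, acetone, reflux
Reagents that add atoms: 4-methylbenzenesulfonyl chloride, Cc1ccc(cc1)S(Cl)(=O)=O
Why: O-sulfonylation should take the para hydroxyl and one ortho hydroxyl and leave the last ortho hydroxyl free, since it is hydrogen-bonded to the ketone (selective protection of a chelated 2-hydroxyaryl ketone).

Step 3
Reactants: 4 1-[2-hydroxy-4,6-bis(tosyloxy)phenyl]hexan-1-one
Product: 5 1-[2-hydroxy-3-iodo-4,6-bis(tosyloxy)phenyl]hexan-1-one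
Conditions: NIS (1.1 equiv), TFA (cat.), MeCN, rt
Reagents that add atoms: N-iodosuccinimide, O=C1CCC(=O)N1I
Why: Electrophilic aromatic iodination should go ortho to the only free phenol, because the alternative position para to it is buried between two tosyloxy groups.

Step 4
Reactants: 5 1-[2-hydroxy-3-iodo-4,6-bis(tosyloxy)phenyl]hexan-1-one
Product: 6 1-[3-iodo-2-isopropoxy-4,6-bis(tosyloxy)phenyl]hexan-1-one
Conditions: i-PrOH, PPh3, DIAD, THF, 0 °C to rt
Reagents that add atoms: propan-2-ol, CC(C)O
Why: Mitsunobu etherification suits this acidic, chelated and hindered phenol and avoids basic conditions that could cause sulfonyl transfer.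

Step 5
Reactants: 6 1-[3-iodo-2-isopropoxy-4,6-bis(tosyloxy)phenyl]hexan-1-one
Product: 8 1-[3-ethynyl-2-isopropoxy-4,6-bis(tosyloxy)phenyl]hexan-1-one, via silylalkyne 7 (not isolated)
Conditions: ethynyltrimethylsilane, Pd(PPh3)2Cl2 (5 mol %), CuI (10 mol %), Et3N, THF, 60 °C; then K2CO3 (cat.), MeOH, 0 °C
Reagents that add atoms: ethynyltrimethylsilane, C#C[Si](C)(C)C
Why: Sonogashira coupling should engage only the aryl iodide (aryl tosylates are inert to this catalyst), and brief methanolysis of the C–Si bond in the same flask should release the terminal alkyne before the sulfonates are touched.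

Step 6
Reactants: 8 1-[3-ethynyl-2-isopropoxy-4,6-bis(tosyloxy)phenyl]hexan-1-one
Product: 9 1-[2,2-dimethyl-5,7-bis(tosyloxy)-2H-chromen-8-yl]hexan-1-one
Conditions: [(XPhos)Au(NCMe)]SbF6 (5 mol %), MeNO2, 4 Å MS, 80 °C
Reagents that add atoms: none
Why: Proposed new method: π-coordination of the cationic monovalent gold centre to the terminal alkyne makes the internal carbon (future C4) electrophilic, and the methine hydrogen of the ortho isopropyl ether (future C2–H) is delivered to it by a through-space 1,5-hydride shift through a six-membered transition state, giving an aryl oxocarbenium ion (O1=C2Me2) and a (Z)-alkenylgold species metalated at C3. The alkenylgold carbon C3 then attacks the oxocarbenium carbon C2 with retention and loss of the gold cation, which forms the C2–C3 bond, closes the pyran ring and returns the catalyst in an overall redox-neutral isomerisation. The closest known reactions are the hydride-shift/cyclisation of aliphatic alkynyl ethers to dihydropyrans and cyclohexenes under gold, platinum or rhodium catalysis and the Lewis-acid-catalysed hydride-transfer cyclisation of ortho-vinylaryl alkyl ethers to chromans; an unactivated terminal aryl alkyne as acceptor for an aryl isopropyl ether is the untested element. The ring closes in a 6-endo-trig manner at the oxocarbenium carbon, with both the C3=C4 bond and the O1=C2 bond inside the new six-membered ring, and no stereocentre is formed. The step needs hydride transfer to win over 5-endo attack of the ether oxygen on the alkyne and over closure through C4 to a 3-methylene-2,3-dihydrobenzofuran: the terminal alkyne places the positive charge on C4 and so disfavours oxygen attack at C3, the C–Au bond at C3 is held cis to the arene next to C2, and the other ortho substituent is a tosylate with neither a hydridic C–H nor a nucleophilic oxygen. The regiochemistry of the annulation relative to the hexanoyl group is fixed because only the oxygen between the ketone and the alkyne carries the isopropyl group.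

Step 7
Reactants: 9 1-[2,2-dimethyl-5,7-bis(tosyloxy)-2H-chromen-8-yl]hexan-1-one
Product: 10 1-(5,7-dihydroxy-2,2-dimethyl-2H-chromen-8-yl)hexan-1-one
Conditions: KOH (6 equiv), MeOH/H2O, 60 °C; then HCl (aq) to pH 4
Reagents that add atoms: none
Why: Hydroxide should cleave both aryl sulfonates at sulfur (they are activated ortho and para to the ketone) while the base-stable 2,2-dimethylchromene and the ketone survive (sulfonate ester saponification).

Step 8
Reactants: 10 1-(5,7-dihydroxy-2,2-dimethyl-2H-chromen-8-yl)hexan-1-one
Product: 11 1-{6-[(dimethylamino)methyl]-5,7-dihydroxy-2,2-dimethyl-2H-chromen-8-yl}hexan-1-one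
Conditions: Me2N=CH2+ I− (1.0 equiv), CH2Cl2, rt; NaHCO3 (aq) work-up
Reagents that add atoms: N,N-dimethylmethyleneiminium iodide (Eschenmoser's salt), C=[N+](C)C.[I-]
Why: Mannich aminomethylation with the preformed iminium salt should occur at C6, the only free position of the phloroglucinol ring and the one flanked by two hydroxyl groups.

Step 9
Reactants: 12 2-methylphloroglucinol
Product: 13 1-(2,4,6-trihydroxy-3-methylphenyl)ethan-1-one
Conditions: AcCl (1.05 equiv), AlCl3 (3.5 equiv), CH2Cl2/PhNO2, 0 °C to rt; HCl (aq) work-up
Reagents that add atoms: acetyl chloride, CC(Cl)=O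
Why: Friedel–Crafts acetylation should occur at one of the two equivalent free ring positions, and the first acyl group deactivates the ring toward a second.

Step 10
Reactants: 14 geraniol
Product: 15 geranyl methyl carbonate, (2E)-3,7-dimethylocta-2,6-dien-1-yl methyl carbonate
Conditions: ClCO2Me, pyridine, CH2Cl2, 0 °C
Reagents that add atoms: methyl chloroformate, COC(Cl)=O
Why: Acylation of the primary allylic alcohol with a chloroformate should give the allylic carbonate without touching the 2E olefin.

Step 11
Reactants: 13 1-(2,4,6-trihydroxy-3-methylphenyl)ethan-1-one; 15 geranyl methyl carbonate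
Product: 16 (4R)-2-acetyl-4-[(2E)-3,7-dimethylocta-2,6-dien-1-yl]-3,5-dihydroxy-4-methylcyclohexa-2,5-dien-1-one
Conditions: Pd2(dba)3·CHCl3 (2.5 mol %), DACH-phenyl ligand N,N'-(trans-cyclohexane-1,2-diyl)bis[2-(diphenylphosphanyl)benzamide] (7.5 mol %, enantiomer chosen for the 4R product), CH2Cl2 (degassed), rt; 15 as limiting reagent
Reagents that add atoms: none
Why: Tsuji–Trost asymmetric allylic alkylation used as a dearomatisation: zerovalent palladium ionises the carbonate to a π-geranyl complex and methoxide, the phenoxide para to the acetyl group attacks the unsubstituted allyl terminus through its methyl-bearing ortho carbon (the more electron-rich carbon, the same preference that turns C-methyl acylphloroglucinols into filicinic acids on further alkylation), and the chiral pocket of the ligand differentiates the two faces of this planar nucleophile, which has a free phenoxide on one side and a ketone-chelated hydroxyl on the other, to set the (R)-configured quaternary carbon.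

Step 12
Reactants: 11 1-{6-[(dimethylamino)methyl]-5,7-dihydroxy-2,2-dimethyl-2H-chromen-8-yl}hexan-1-one; 16 (4R)-2-acetyl-4-[(2E)-3,7-dimethylocta-2,6-dien-1-yl]-3,5-dihydroxy-4-methylcyclohexa-2,5-dien-1-one
Product: 17 (4R)-2-acetyl-4-[(2E)-3,7-dimethylocta-2,6-dien-1-yl]-6-[(8-hexanoyl-5,7-dihydroxy-2,2-dimethyl-2H-chromen-6-yl)methyl]-3,5-dihydroxy-4-methylcyclohexa-2,5-dien-1-one
Conditions: 1,4-dioxane, 90 °C, argon
Reagents that add atoms: none
Why: Thermal loss of dimethylamine from the phenolic Mannich base, assisted by proton transfer from the acidic β-triketone 16, should generate an ortho-quinone methide that is trapped in a Michael addition by C6 of the triketone enolate (its only C–H carbon), and rearomatisation gives the methylene bridge without touching the quaternary stereocentre.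

**Compound list**

1 | phloroglucinol (benzene-1,3,5-triol) | Oc1cc(O)cc(O)c1 | starting material
2 | hexanoyl chloride | CCCCCC(Cl)=O | starting material
3 | 1-(2,4,6-trihydroxyphenyl)hexan-1-one | CCCCCC(=O)c1c(O)cc(O)cc1O | intermediate
4 | 1-[2-hydroxy-4,6-bis(tosyloxy)phenyl]hexan-1-one | CCCCCC(=O)c1c(O)cc(OS(=O)(=O)c2ccc(C)cc2)cc1OS(=O)(=O)c1ccc(C)cc1 | intermediate
5 | 1-[2-hydroxy-3-iodo-4,6-bis(tosyloxy)phenyl]hexan-1-one | CCCCCC(=O)c1c(O)c(I)c(OS(=O)(=O)c2ccc(C)cc2)cc1OS(=O)(=O)c1ccc(C)cc1 | intermediate
6 | 1-[3-iodo-2-isopropoxy-4,6-bis(tosyloxy)phenyl]hexan-1-one | CCCCCC(=O)c1c(OC(C)C)c(I)c(OS(=O)(=O)c2ccc(C)cc2)cc1OS(=O)(=O)c1ccc(C)cc1 | intermediate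
7 | 1-{2-isopropoxy-4,6-bis(tosyloxy)-3-[(trimethylsilyl)ethynyl]phenyl}hexan-1-one (silylalkyne) | CCCCCC(=O)c1c(OC(C)C)c(C#C[Si](C)(C)C)c(OS(=O)(=O)c2ccc(C)cc2)cc1OS(=O)(=O)c1ccc(C)cc1 | intermediate
8 | 1-[3-ethynyl-2-isopropoxy-4,6-bis(tosyloxy)phenyl]hexan-1-one | CCCCCC(=O)c1c(OC(C)C)c(C#C)c(OS(=O)(=O)c2ccc(C)cc2)cc1OS(=O)(=O)c1ccc(C)cc1 | intermediate
9 | 1-[2,2-dimethyl-5,7-bis(tosyloxy)-2H-chromen-8-yl]hexan-1-one | CCCCCC(=O)c1c(OS(=O)(=O)c2ccc(C)cc2)cc(OS(=O)(=O)c2ccc(C)cc2)c2C=CC(C)(C)Oc12 | intermediate
10 | 1-(5,7-dihydroxy-2,2-dimethyl-2H-chromen-8-yl)hexan-1-one | CCCCCC(=O)c1c(O)cc(O)c2C=CC(C)(C)Oc12 | intermediate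
11 | 1-{6-[(dimethylamino)methyl]-5,7-dihydroxy-2,2-dimethyl-2H-chromen-8-yl}hexan-1-one | CCCCCC(=O)c1c(O)c(CN(C)C)c(O)c2C=CC(C)(C)Oc12 | intermediate
12 | 2-methylphloroglucinol (2-methylbenzene-1,3,5-triol) | Cc1c(O)cc(O)cc1O | starting material
13 | 1-(2,4,6-trihydroxy-3-methylphenyl)ethan-1-one | CC(=O)c1c(O)cc(O)c(C)c1O | intermediate
14 | geraniol, (2E)-3,7-dimethylocta-2,6-dien-1-ol | CC(C)=CCC/C(C)=C/CO | starting material
15 | geranyl methyl carbonate, (2E)-3,7-dimethylocta-2,6-dien-1-yl methyl carbonate | COC(=O)OC/C=C(\C)CCC=C(C)C | intermediate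
16 | (4R)-2-acetyl-4-[(2E)-3,7-dimethylocta-2,6-dien-1-yl]-3,5-dihydroxy-4-methylcyclohexa-2,5-dien-1-one | CC(=O)C1=C(O)[C@](C)(C/C=C(\C)CCC=C(C)C)C(O)=CC1=O | intermediate
17 | (4R)-2-acetyl-4-[(2E)-3,7-dimethylocta-2,6-dien-1-yl]-6-[(8-hexanoyl-5,7-dihydroxy-2,2-dimethyl-2H-chromen-6-yl)methyl]-3,5-dihydroxy-4-methylcyclohexa-2,5-dien-1-one | CCCCCC(=O)c1c(O)c(CC2=C(O)[C@@](C)(C/C=C(\C)CCC=C(C)C)C(O)=C(C(C)=O)C2=O)c(O)c2c1OC(C)(C)C=C2 | target

**Step count and risks**

Total step count: 12. Longest linear sequence: 9 steps (steps 1 to 8, then step 12).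

Steps most likely to fail:

Step 6. The hydride transfer may be too slow, because the ether oxygen is conjugated to an electron-poor ring and is a weak activator of the C–H bond. Gold-catalysed hydration of the alkyne, attack of the ether oxygen on the alkyne, or closure through C4 to a five-membered ring may then take over. The fallback uses known chemistry and builds the pyran ring by another bond. It sets out from compound 3: sulfonylation of the para hydroxyl alone (TsCl, 1.0 equiv, K2CO3, acetone, rt) should give 1-[2,6-dihydroxy-4-(tosyloxy)phenyl]hexan-1-one F1. Condensation of F1 with 3-methylbut-2-enal under ethylenediammonium diacetate catalysis in hot toluene (Knoevenagel condensation, then oxa-6π electrocyclisation) should give 1-[7-hydroxy-2,2-dimethyl-5-(tosyloxy)-2H-chromen-8-yl]hexan-1-one F2. The two remaining hydroxyl groups of F1 are equivalent, so only one chromene can form. Saponification of the sulfonate (KOH, MeOH/H2O, 60 °C) brings the sequence back to the route at compound 10.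

Step 11. Facial selectivity on the planar phenoxide may be poor. Allylation may also occur at the unsubstituted ring carbon or on oxygen, a second allylation of the product may follow, and the 2E geometry may erode through π-σ-π isomerisation. The fallback replaces asymmetric catalysis by resolution. It sets out from compound 13: alkylation with geranyl bromide (NaOMe, MeOH, 0 °C) should give racemic 2-acetyl-4-[(2E)-3,7-dimethylocta-2,6-dien-1-yl]-3,5-dihydroxy-4-methylcyclohexa-2,5-dien-1-one F3. Preparative chromatography on a chiral stationary phase (amylose tris(3,5-dimethylphenylcarbamate)) should separate the (4R)-enantiomer, at which point the sequence is back on the route at compound 16, from the (4S)-enantiomer F4, which is set aside.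

Step 12. The ortho-quinone methide may oligomerise or be captured on oxygen. At 90 °C in the presence of the liberated amine the methylene bridge may also scramble by retro-Michael and re-addition, giving symmetric dimers. The fallback joins the halves by reductive alkylation at room temperature. It sets out from compound 10: Vilsmeier–Haack formylation (POCl3, DMF, MeCN, 0 °C to rt; NaOAc (aq)) at the only free ring position should give 8-hexanoyl-5,7-dihydroxy-2,2-dimethyl-2H-chromene-6-carbaldehyde F5. Treatment of F5 with compound 16, L-proline (cat.) and Hantzsch ester in CH2Cl2 at rt (Knoevenagel condensation, then conjugate hydride transfer to the alkylidene intermediate) should deliver the methylene bridge directly, returning to the route at compound 17.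

**Further compounds**

F1 | step 6 | 1-[2,6-dihydroxy-4-(tosyloxy)phenyl]hexan-1-one | CCCCCC(=O)c1c(O)cc(OS(=O)(=O)c2ccc(C)cc2)cc1O
F2 | step 6 | 1-[7-hydroxy-2,2-dimethyl-5-(tosyloxy)-2H-chromen-8-yl]hexan-1-one | CCCCCC(=O)c1c(O)cc(OS(=O)(=O)c2ccc(C)cc2)c2C=CC(C)(C)Oc12
F3 | step 11 | racemic 2-acetyl-4-[(2E)-3,7-dimethylocta-2,6-dien-1-yl]-3,5-dihydroxy-4-methylcyclohexa-2,5-dien-1-one | CC(=O)C1=C(O)C(C)(C/C=C(\C)CCC=C(C)C)C(O)=CC1=O
F4 | step 11 | (4S)-2-acetyl-4-[(2E)-3,7-dimethylocta-2,6-dien-1-yl]-3,5-dihydroxy-4-methylcyclohexa-2,5-dien-1-one | CC(=O)C1=C(O)[C@@](C)(C/C=C(\C)CCC=C(C)C)C(O)=CC1=O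
F5 | step 12 | 8-hexanoyl-5,7-dihydroxy-2,2-dimethyl-2H-chromene-6-carbaldehyde | CCCCCC(=O)c1c(O)c(C=O)c(O)c2C=CC(C)(C)Oc12
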